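Compound numbers are those of the steps below. Atom labels: C10 carries ring B and the pyran oxygen, C11 carries ring A (the prenylated ring). In the bicyclo[3.2.0]heptane, C1′ and C5′ are the ring-fusion methines, C2′ the methyl carbinol carbon, C6′ the CMe2 carbon and C7′ the methine bonded to C11.

## The problem

Target 33 is a pentacycle: a dibenz[b,f]oxepine whose C10=C11 double bond is also the enol-ether double bond of a 2H-pyran (O, C10, C11, C7′, C1′, C2′). The pyran shares C7′–C1′ with the cyclobutane and C1′–C2′ with the cyclopentane of a 6,6-dimethylbicyclo[3.2.0]heptane. There are four contiguous stereocentres: the three cyclobutane methines C1′, C5′ and C7′, all cis, and the quaternary C2′ with methyl exo and oxygen endo. A four/five ring fusion can only be cis, so one cyclobutane centre of defined absolute configuration can dictate the other two if the rings are closed onto it. The folded bicycle then directs a nucleophile to the convex face of a C2′ ketone, so absolute configuration has to be introduced only once. The o-prenylphenol (acid closes it to a chroman), the electron-rich diaryl enol ether (aqueous acid, oxidants), the free resorcinol-type phenols and the strained ring exclude strong acid, hydrogenation and late oxidation. The enabling feature appears when the pyran O–C10 bond is opened in the mind: C10 becomes an aryl ketone and C2′ a tertiary alcohol, that is, methyl plus cyclopentanone. The chain C10–C11–C7′–C1′–C2′ is then a 1,5-dicarbonyl unit with ring A on C11 and C7′–C1′ inside a cyclobutane. This is the pattern left by an enol–alkene [2+2] photocycloaddition followed by retro-aldol opening (de Mayo reaction).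

## Retrosynthesis

**33 to 30.** The two silyl ethers are removed first (32), then the pyran O–C10 bond is cut to give hydroxy ketone 30. Cutting O–C2′ instead would require a tertiary cation next to a prenyl group. The chosen cut asks only for hemiketal formation and loss of water under mild acid, with the o-prenylphenol still silylated so that it cannot cyclise. The forward step needs the C2′ hydroxyl endo.

**30 to 28.** The C2′–CH3 bond is cut. This returns a cyclopentanone, exactly what a retro-aldol opening leaves, and postpones the fourth stereocentre to a convex-face addition. The forward reaction must select the cyclopentanone over the C10 aryl ketone; the C10 ketone is masked as its enolate, which is the more acidic site by far.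

**28 to 25.** The C10–ring B bond is cut (Friedel–Crafts acylation) back to acid 26 and its methyl ester 25. The position attacked is para to a silyloxy group and ortho to the diaryl ether oxygen, the most nucleophilic carbon in the molecule, and the diaryl ether pre-organises the seven-membered ring. Cutting C11–ring A or the ether oxygen instead would leave the hindered C7′–C11 bond or the terpenoid core unsolved. The price is an acid-mediated step in the presence of the prenyl group.

**25 to 22 (key disconnection).** The bonds C7′–C11 and C1′–C2′ are cut together with the cyclopentanone ring. β-Keto ester 22 has one stereocentre that matters, one ring fewer in the core and no cyclobutane substituents to control. The forward reaction is asked to add the enol C=C across the tethered 3,3-dimethylcyclobutene and to fragment the temporary cyclobutanol. Three choices support it from within. The α-aryl group makes the keto ester strongly enolised and shifts its absorption beyond that of the aryl ethers. The triisopropylsilyl ethers allow a hydrocarbon solvent in which the chelated enol dominates. Light is filtered through Pyrex.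

**22 to 19 + 11.** The bond between the aryl-bearing carbon and the ketone carbonyl is cut (Claisen-type C-acylation of the arylacetate enolate by acyl imidazole 20). This is the convergent point; both halves carry their full functionality and no stereocentre is formed.

**11 to 3 + 4.** Acid 11 comes from ester 10, the cyclobutene from enol triflate 9 and this from cyclobutanone 7, where only one α-carbon can enolise. Both ring bonds of 7 are cut to a keteniminium ion from chiral amide 3 and methyl pent-4-enoate 4. The cycloaddition places the side chain next to the gem-dimethyl carbon, which is the substitution pattern required, and sets the one stereocentre that later controls the others.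

**19 to 14 + 12.** The aryl–prenyl bond (Stille coupling of bromide 18) and the diaryl ether bond (Chan–Lam coupling of phenol 17 with boronic acid 13) are cut. Bromide 17 follows from 2,4-dihydroxyphenylacetic acid 14 by esterification (15), silylation of the unhindered 4-hydroxyl (16) and bromination para to the remaining phenol. Boronic acid 13 is the silyl ether of 12.

## Roads not taken

**Alternative 1:** The cyclobutane is carved from a diquinane: the C6′–C7′ bond is made by ring contraction. A Pauson–Khand cyclisation would give the bicyclo[3.3.0]octane; gem-dimethylation and diazo transfer would lead to diazo ketone A1; irradiation in methanol (Wolff rearrangement) would give ester A2.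
- Merits: each reaction type is thoroughly established, and the photochemical step runs on a small substrate with no competing chromophore. In that respect it is safer than step 13.
- Weak points: A2 holds only the terpenoid carbons, and its ester carbon must become C11. Ring A, C10 and ring B would all have to be attached afterwards at a neopentyl-like, endo position. The ester stereocentre arises by kinetic protonation and can epimerise to the trans isomer, which cannot close the pyran. The two α-positions of the diquinanone must be differentiated, and absolute configuration still needs an asymmetric cyclisation or a resolution.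
- Comparison: against the more reliable photochemistry of this road, the chosen plan sets convergence. Its photoproduct 25 already contains every carbon except the C2′ methyl, with the right oxidation level at C10 and C2′.

**Alternative 2:** Both cyclobutane bonds (C1′–C5′ and C6′–C7′) are cut at once. Butenolide A4, available from (R)-linalool A3, would be irradiated with acetone sensitisation to give tricyclic lactone A5.
- Merits: C2′ comes from the chiral pool and the lactone tether relays it to the three cyclobutane centres. No auxiliary and no face-selective methyl addition are needed. In stereochemical economy and in step count to the terpenoid core this road is better than the chosen one.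
- Weak points: the lactone carbonyl carbon of A5 corresponds to C11. It must receive ring A, be extended by C10, and end as an sp2 carbon in a seven-membered ring. This amounts to a one-carbon ring expansion of the lactone at a hindered centre, followed by a C10=C11-forming closure between two diaryl carbons, passing through ketones with an epimerisable C7′.
- Comparison: the chosen plan pays for its weaker stereochemical economy with a much shorter and better-precedented end game (acylation, methyl addition, dehydration).

**Alternative 3:** The C11–ring A and O–ring B bonds are cut. 2-Fluoroaryl ketone A6 and bromophenol A7 would be joined by Pd(OAc)2/XPhos/NaOtBu α-arylation followed by phenoxide displacement of fluoride, giving oxepinone A8 in one pot.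
- Merits: the oxepinone is closed without acid, so the prenyl group is never exposed to an electrophilic medium. This is a real advantage over step 15, and the aromatic part is assembled very convergently.
- Weak points: A6 already contains the complete bicycle with all four stereocentres, so the central problem is deferred to a further key step. The arylation must occur at a methylene flanked by the endo cyclobutane, with an electron-rich bromophenoxide. The para silyloxy group weakens activation of the fluoride. NaOtBu at elevated temperature threatens aryl silyl ethers.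
- Comparison: the chosen plan sets against the acid-free ring closure its solution of the cyclobutane and the C7′–C11 bond in one step. It answers the acid problem with the mildest acylating system and with full silylation of the o-prenylphenol.

Key step: step 13

Assumption: the route is written for the enantiomer of the auxiliary that delivers the (S)-cyclobutanone 7; the sense of induction is to be established on the first run.

Abbreviations: TIPS = triisopropylsilyl; Ar = 5-(3-methylbut-2-en-1-yl)-4-(TIPS-oxy)-2-[3-(TIPS-oxy)phenoxy]phenyl.

## Route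

Step 1
Reactants: 1 isobutyryl chloride; 2 trans-2,5-dimethylpyrrolidine (the enantiomer that gives (S)-7 in step 2)
Product: 3 2-methyl-1-(trans-2,5-dimethylpyrrolidin-1-yl)propan-1-one
Conditions: Et3N, CH2Cl2, 0 °C to rt
Reagents that add atoms: none
Why: N-acylation of a secondary amine by an acid chloride; the auxiliary stereocentres are not touched.

Step 2
Reactants: 3 2-methyl-1-(trans-2,5-dimethylpyrrolidin-1-yl)propan-1-one; 4 methyl pent-4-enoate
Product: 7 methyl 3-[(1S)-2,2-dimethyl-3-oxocyclobutyl]propanoate, via keteniminium triflate 5 (not isolated), via cyclobutaniminium triflate 6 (not isolated)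
Conditions: Tf2O, 2,4,6-collidine, ClCH2CH2Cl, -20 °C; 4 (3 equiv), 80 °C; then aq. NaHCO3, rt
Reagents that add atoms: water, O
Why: Keteniminium–alkene [2+2] cycloaddition: the terminal CH2 of 4 attacks the central carbon of 5 and the CMe2 carbon closes on the internal carbon, so the side chain ends next to the gem-dimethyl group. The C2-symmetric pyrrolidine differentiates the alkene faces and sets the ring stereocentre; hydrolysis of 6 releases ketone and auxiliary.

Step 3
Reactants: 7 methyl 3-[(1S)-2,2-dimethyl-3-oxocyclobutyl]propanoate
Product: 9 methyl 3-[(1S)-4,4-dimethyl-3-(trifluoromethanesulfonyloxy)cyclobut-2-en-1-yl]propanoate, via potassium enolate 8 (not isolated)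
Conditions: KN(SiMe3)2, THF, -78 °C; N-(5-chloropyridin-2-yl)bis(trifluoromethanesulfonimide), -78 to -40 °C
Reagents that add atoms: N-(5-chloropyridin-2-yl)bis(trifluoromethanesulfonimide), O=S(=O)(N(c1ccc(Cl)cn1)S(=O)(=O)C(F)(F)F)C(F)(F)F
Why: Enol triflate formation: only the CH2 side of the ketone can enolise and the ketone is far more acidic than the ester, so kinetic deprotonation and O-sulfonylation at low temperature give one enol triflate before the enolate can attack the ester.

Step 4
Reactants: 9 methyl 3-[(1S)-4,4-dimethyl-3-(trifluoromethanesulfonyloxy)cyclobut-2-en-1-yl]propanoate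
Product: 10 methyl 3-[(1S)-4,4-dimethylcyclobut-2-en-1-yl]propanoate
Conditions: Pd(OAc)2 (5 mol%), PPh3, HCO2H, Bu3N, DMF, 40 °C
Reagents that add atoms: none
Why: Palladium-catalysed formate reduction of an enol triflate (oxidative addition to zerovalent palladium, formate exchange, loss of CO2, C–H reductive elimination); ester and allylic stereocentre are untouched and the mild temperature limits alkene migration.

Step 5
Reactants: 10 methyl 3-[(1S)-4,4-dimethylcyclobut-2-en-1-yl]propanoate
Product: 11 3-[(1S)-4,4-dimethylcyclobut-2-en-1-yl]propanoic acid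
Conditions: LiOH, THF/H2O, rt; then dil. HCl, 0 °C
Reagents that add atoms: lithium hydroxide, [Li+].[OH-]
Why: Saponification of an unhindered methyl ester; the cyclobutene and its stereocentre are inert to aqueous hydroxide.

Step 6
Reactants: 12 3-hydroxyphenylboronic acid
Product: 13 [3-(TIPS-oxy)phenyl]boronic acid
Conditions: TIPSCl, imidazole, DMF, rt; aqueous work-up
Reagents that add atoms: triisopropylsilyl chloride, CC(C)[Si](Cl)(C(C)C)C(C)C
Why: Phenol silylation; any B–O–Si bond is hydrolysed on work-up. TIPS is chosen because an unhindered aryl TIPS ether tolerates the later enolate and ester-cleavage steps better than smaller silyl groups.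

Step 7
Reactants: 14 2,4-dihydroxyphenylacetic acid
Product: 15 methyl 2-(2,4-dihydroxyphenyl)acetate
Conditions: MeOH, H2SO4 (cat.), reflux
Reagents that add atoms: methanol, CO
Why: Fischer esterification; the large excess of methanol holds the open ester against lactonisation to the benzofuranone.

Step 8
Reactants: 15 methyl 2-(2,4-dihydroxyphenyl)acetate
Product: 16 methyl 2-[2-hydroxy-4-(TIPS-oxy)phenyl]acetate
Conditions: TIPSCl (1.05 equiv), imidazole, CH2Cl2, 0 °C
Reagents that add atoms: triisopropylsilyl chloride, CC(C)[Si](Cl)(C(C)C)C(C)C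
Why: Selective silylation: the 4-hydroxyl has two free ortho positions, whereas the 2-hydroxyl is flanked by the CH2CO2Me arm, so the bulky silyl chloride takes the 4-position.

Step 9
Reactants: 16 methyl 2-[2-hydroxy-4-(TIPS-oxy)phenyl]acetate
Product: 17 methyl 2-[5-bromo-2-hydroxy-4-(TIPS-oxy)phenyl]acetate
Conditions: NBS (1.0 equiv), MeCN, -20 to 0 °C
Reagents that add atoms: N-bromosuccinimide, O=C1CCC(=O)N1Br
Why: Electrophilic aromatic bromination para to the free phenol and ortho to the silyloxy group; the only other activated position lies between the two oxygens and is screened by the TIPS group.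

Step 10
Reactants: 17 methyl 2-[5-bromo-2-hydroxy-4-(TIPS-oxy)phenyl]acetate; 13 [3-(TIPS-oxy)phenyl]boronic acid
Product: 18 methyl 2-{5-bromo-4-(TIPS-oxy)-2-[3-(TIPS-oxy)phenoxy]phenyl}acetate
Conditions: Cu(OAc)2 (2 equiv), pyridine, 4 Å MS, CH2Cl2, air, rt
Reagents that add atoms: none
Why: Chan–Lam O-arylation of a phenol by an arylboronic acid at room temperature; the aryl bromide, the ester and the silyl ethers are inert to divalent copper acetate and pyridine.

Step 11
Reactants: 18 methyl 2-{5-bromo-4-(TIPS-oxy)-2-[3-(TIPS-oxy)phenoxy]phenyl}acetate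
Product: 19 methyl 2-{5-(3-methylbut-2-en-1-yl)-4-(TIPS-oxy)-2-[3-(TIPS-oxy)phenoxy]phenyl}acetate (methyl 2-Ar-acetate)
Conditions: Bu3SnCH2CH=CMe2, Pd(PPh3)4 (5 mol%), DMF, 100 °C
Reagents that add atoms: tributyl(3-methylbut-2-en-1-yl)stannane, CCCC[Sn](CCCC)(CCCC)CC=C(C)C
Why: Stille coupling under neutral conditions, which spare the silyl ethers and the ester; reductive elimination at the less hindered allyl terminus gives the linear prenyl arene.

Step 12
Reactants: 11 3-[(1S)-4,4-dimethylcyclobut-2-en-1-yl]propanoic acid; 19 methyl 2-Ar-acetate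
Product: 22 methyl 2-Ar-5-[(1S)-4,4-dimethylcyclobut-2-en-1-yl]-3-oxopentanoate (keto/enol mixture; both C2 epimers), via acyl imidazole 20 (not isolated), via lithium ester enolate 21 (not isolated)
Conditions: 11, CDI, THF, rt; 19, LiN(SiMe3)2 (3.1 equiv), THF, -78 °C; combine, -78 to -20 °C; aq. NH4Cl
Reagents that add atoms: none
Why: Claisen-type C-acylation of an arylacetate enolate by an acyl imidazole; the extra base takes up the liberated imidazole and the acidic product, which drives the reaction and prevents double acylation.

Step 13
Reactants: 22 methyl 2-Ar-5-[(1S)-4,4-dimethylcyclobut-2-en-1-yl]-3-oxopentanoate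
Product: 25 methyl 2-Ar-2-[(1R,5S,7S)-6,6-dimethyl-2-oxobicyclo[3.2.0]heptan-7-yl]acetate (both epimers at the aryl-bearing carbon), via Z-enol tautomer 23 (not isolated), via cyclobutanol photoadduct 24 (not isolated)
Conditions: hν (300 nm lamps, Pyrex), degassed cyclohexane (5 mM), rt; then Et3N (cat.), rt
Reagents that add atoms: none
Why: In cyclohexane the α-aryl β-keto ester sits largely as the chelated Z-enol 23, the only chromophore of 22 that absorbs appreciably at or above 300 nm; its excited (triplet) state bonds through the oxygenated carbon to the nearer cyclobutene carbon, leaving a benzylic, ester-stabilised radical and a cyclobutyl radical that combine to the bicyclo[2.2.0]hexanol 24. The push–pull cyclobutanol then opens by retro-aldol cleavage of the bond between the two former enol carbons (strain release, aryl- and ester-stabilised carbanion), unveiling the cyclopentanone and the arylacetate; the trace of Et3N completes this. The closest known reaction type is the intramolecular de Mayo reaction of enolised 1,3-dicarbonyl compounds with tethered cycloalkenes, and cyclobutenes are established partners in enol and enone [2+2] photocycloadditions. The one ring that remains, the cyclopentanone, is closed in the first bond-forming event by 1,5-closure of the 1,6-diene (five-membered ring, exo mode); the four-membered ring closed by diradical recombination is the temporary one. Both new stereocentres, C1 and C7 of the bicycle, are fixed by the existing cyclobutene stereocentre (C5): the three-atom tether reaches only the alkene face it is attached to, and a bicyclo[2.2.0]hexane can only be cis-fused, so both new bonds are cis to the side chain. The step needs straight and not crossed regiochemistry, which the three-atom tether and the stabilised radical at the aryl-bearing carbon secure, and enolisation toward the ketone only, which a β-keto ester guarantees. It also needs the prenyl alkene and the aryl ethers to stay out: the prenyl group is meta to the reacting side chain and cannot reach the enol, high dilution suppresses intermolecular addition, and Pyrex-filtered light is not absorbed by the aryl ethers. The aryl-bearing carbon emerges as a mixture, which is harmless because it becomes sp2 later.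

Step 14
Reactants: 25 methyl 2-Ar-2-[(1R,5S,7S)-6,6-dimethyl-2-oxobicyclo[3.2.0]heptan-7-yl]acetate
Product: 26 2-Ar-2-[(1R,5S,7S)-6,6-dimethyl-2-oxobicyclo[3.2.0]heptan-7-yl]acetic acid
Conditions: Me3SnOH (5 equiv), ClCH2CH2Cl, 80 °C; then dil. HCl wash
Reagents that add atoms: trimethyltin hydroxide, C[Sn](C)(C)O
Why: Tin hydroxide-mediated methyl ester hydrolysis, chosen because aqueous alkali would strip the aryl silyl ethers; the ketone, the prenyl group and the ring stereocentres are not affected, and the α-carbon is already a mixture.

Step 15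
Reactants: 26 2-Ar-2-[(1R,5S,7S)-6,6-dimethyl-2-oxobicyclo[3.2.0]heptan-7-yl]acetic acid
Product: 28 11-[(1R,5S,7S)-6,6-dimethyl-2-oxobicyclo[3.2.0]heptan-7-yl]-2-(3-methylbut-2-en-1-yl)-3,7-bis(TIPS-oxy)dibenz[b,f]oxepin-10(11H)-one (both C11 epimers), via mixed trifluoroacetic anhydride 27 (not isolated)
Conditions: (CF3CO)2O (2.5 equiv), CH2Cl2, 0 °C to rt
Reagents that add atoms: none
Why: Intramolecular Friedel–Crafts acylation through the acyl trifluoroacetate: ring B is attacked para to its silyloxy group and ortho to the ether oxygen, the only activated position within reach. Trifluoroacetic acid in cold CH2Cl2 is the weakest acid that mediates the closure, chosen to spare the prenyl group.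

Step 16
Reactants: 28 11-[(1R,5S,7S)-6,6-dimethyl-2-oxobicyclo[3.2.0]heptan-7-yl]-2-(3-methylbut-2-en-1-yl)-3,7-bis(TIPS-oxy)dibenz[b,f]oxepin-10(11H)-one
Product: 30 11-[(1R,2R,5S,7S)-2-hydroxy-2,6,6-trimethylbicyclo[3.2.0]heptan-7-yl]-2-(3-methylbut-2-en-1-yl)-3,7-bis(TIPS-oxy)dibenz[b,f]oxepin-10(11H)-one (both C11 epimers), via lithium enolate 29 (not isolated)
Conditions: LiN(SiMe3)2 (1.05 equiv), THF, -78 to 0 °C; MeMgBr/CeCl3 (3 equiv), -78 °C; aq. NH4Cl
Reagents that add atoms: methylmagnesium bromide, C[Mg]Br
Why: The doubly benzylic C11–H is by far the most acidic, so equilibration gives the aryl ketone enolate 29, which masks C10. The weakly basic organocerium reagent then adds to the enolisable cyclopentanone from the convex face, away from the cyclobutane and its endo substituent, placing methyl exo and hydroxyl endo at C2 (organocerium 1,2-addition).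

Step 17
Reactants: 30 11-[(1R,2R,5S,7S)-2-hydroxy-2,6,6-trimethylbicyclo[3.2.0]heptan-7-yl]-2-(3-methylbut-2-en-1-yl)-3,7-bis(TIPS-oxy)dibenz[b,f]oxepin-10(11H)-one
Product: 32 bis(TIPS) ether of the target (pyran closed; configuration as in 30), via cyclic hemiketal 31 (not isolated)
Conditions: PPTS (0.2 equiv), 4 Å MS, toluene, 60 °C
Reagents that add atoms: none
Why: Acid-catalysed cyclodehydration: the endo hydroxyl adds to the C10 ketone and the aryl-stabilised oxocarbenium ion loses the C11 proton to give the conjugated enol ether, removing the C11 mixture. The weak acid and the silylated phenol keep the prenyl group from cyclising.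

Step 18
Reactants: 32 bis(TIPS) ether of the target
Product: 33 CNP0185814.1
Conditions: Bu4NF (2.5 equiv), AcOH (2.5 equiv), THF, 0 °C
Reagents that add atoms: none
Why: Fluoride cleavage of aryl silyl ethers; buffering with acetic acid avoids free phenoxide and leaves the enol ether and the o-prenylphenol intact.

## Compound list

1 | isobutyryl chloride | CC(C)C(Cl)=O | starting material
2 | trans-2,5-dimethylpyrrolidine (one enantiomer; the structures of 2, 3, 5 and 6 do not show its hand) | CC1CCC(C)N1 | starting material
3 | 2-methyl-1-(trans-2,5-dimethylpyrrolidin-1-yl)propan-1-one | CC(C)C(=O)N1C(C)CCC1C | intermediate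
4 | methyl pent-4-enoate | COC(=O)CCC=C | starting material
5 | keteniminium triflate from 3 (not isolated) | CC(C)=C=[N+]1C(C)CCC1C.[O-]S(=O)(=O)C(F)(F)F | intermediate
6 | cyclobutaniminium triflate (not isolated) | COC(=O)CC[C@H]1CC(=[N+]2C(C)CCC2C)C1(C)C.[O-]S(=O)(=O)C(F)(F)F | intermediate
7 | methyl 3-[(1S)-2,2-dimethyl-3-oxocyclobutyl]propanoate | COC(=O)CC[C@H]1CC(=O)C1(C)C | intermediate
8 | potassium enolate of 7 (not isolated) | COC(=O)CC[C@H]1C=C([O-])C1(C)C.[K+] | intermediate
9 | methyl 3-[(1S)-4,4-dimethyl-3-(trifluoromethanesulfonyloxy)cyclobut-2-en-1-yl]propanoate | COC(=O)CC[C@H]1C=C(OS(=O)(=O)C(F)(F)F)C1(C)C | intermediate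
10 | methyl 3-[(1S)-4,4-dimethylcyclobut-2-en-1-yl]propanoate | COC(=O)CC[C@H]1C=CC1(C)C | intermediate
11 | 3-[(1S)-4,4-dimethylcyclobut-2-en-1-yl]propanoic acid | OC(=O)CC[C@H]1C=CC1(C)C | intermediate
12 | 3-hydroxyphenylboronic acid | OB(O)c1cccc(O)c1 | starting material
13 | [3-(triisopropylsilyloxy)phenyl]boronic acid | OB(O)c1cccc(O[Si](C(C)C)(C(C)C)C(C)C)c1 | intermediate
14 | 2,4-dihydroxyphenylacetic acid | OC(=O)Cc1ccc(O)cc1O | starting material
15 | methyl 2-(2,4-dihydroxyphenyl)acetate | COC(=O)Cc1ccc(O)cc1O | intermediate
16 | methyl 2-[2-hydroxy-4-(triisopropylsilyloxy)phenyl]acetate | COC(=O)Cc1ccc(O[Si](C(C)C)(C(C)C)C(C)C)cc1O | intermediate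
17 | methyl 2-[5-bromo-2-hydroxy-4-(triisopropylsilyloxy)phenyl]acetate | COC(=O)Cc1cc(Br)c(O[Si](C(C)C)(C(C)C)C(C)C)cc1O | intermediate
18 | methyl 2-{5-bromo-4-(triisopropylsilyloxy)-2-[3-(triisopropylsilyloxy)phenoxy]phenyl}acetate | COC(=O)Cc1cc(Br)c(O[Si](C(C)C)(C(C)C)C(C)C)cc1Oc1cccc(O[Si](C(C)C)(C(C)C)C(C)C)c1 | intermediate
19 | methyl 2-{5-(3-methylbut-2-en-1-yl)-4-(triisopropylsilyloxy)-2-[3-(triisopropylsilyloxy)phenoxy]phenyl}acetate | COC(=O)Cc1cc(CC=C(C)C)c(O[Si](C(C)C)(C(C)C)C(C)C)cc1Oc1cccc(O[Si](C(C)C)(C(C)C)C(C)C)c1 | intermediate
20 | 1-{3-[(1S)-4,4-dimethylcyclobut-2-en-1-yl]propanoyl}imidazole (not isolated) | O=C(CC[C@H]1C=CC1(C)C)n1ccnc1 | intermediate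
21 | lithium enolate of 19 (not isolated) | [Li+].COC([O-])=Cc1cc(CC=C(C)C)c(O[Si](C(C)C)(C(C)C)C(C)C)cc1Oc1cccc(O[Si](C(C)C)(C(C)C)C(C)C)c1 | intermediate
22 | methyl 2-Ar-5-[(1S)-4,4-dimethylcyclobut-2-en-1-yl]-3-oxopentanoate, mixture at C2 | COC(=O)C(c1cc(CC=C(C)C)c(O[Si](C(C)C)(C(C)C)C(C)C)cc1Oc1cccc(O[Si](C(C)C)(C(C)C)C(C)C)c1)C(=O)CC[C@H]1C=CC1(C)C | intermediate
23 | methyl (Z)-2-Ar-5-[(1S)-4,4-dimethylcyclobut-2-en-1-yl]-3-hydroxypent-2-enoate, enol tautomer of 22 (not isolated) | COC(=O)/C(c1cc(CC=C(C)C)c(O[Si](C(C)C)(C(C)C)C(C)C)cc1Oc1cccc(O[Si](C(C)C)(C(C)C)C(C)C)c1)=C(\O)CC[C@H]1C=CC1(C)C | intermediate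
24 | tricyclic cyclobutanol photoadduct: bicyclo[2.2.0]hexanol fused to cyclopentane, all ring fusions cis, aryl-bearing carbon undefined (not isolated) | COC(=O)C1(c4cc(CC=C(C)C)c(O[Si](C(C)C)(C(C)C)C(C)C)cc4Oc4cccc(O[Si](C(C)C)(C(C)C)C(C)C)c4)[C@]2(O)CC[C@H]3[C@@H]2[C@@H]1C3(C)C | intermediate
25 | methyl 2-Ar-2-[(1R,5S,7S)-6,6-dimethyl-2-oxobicyclo[3.2.0]heptan-7-yl]acetate, mixture at the aryl-bearing carbon | COC(=O)C(c1cc(CC=C(C)C)c(O[Si](C(C)C)(C(C)C)C(C)C)cc1Oc1cccc(O[Si](C(C)C)(C(C)C)C(C)C)c1)[C@@H]1[C@H]2[C@H](CCC2=O)C1(C)C | intermediate
26 | 2-Ar-2-[(1R,5S,7S)-6,6-dimethyl-2-oxobicyclo[3.2.0]heptan-7-yl]acetic acid | OC(=O)C(c1cc(CC=C(C)C)c(O[Si](C(C)C)(C(C)C)C(C)C)cc1Oc1cccc(O[Si](C(C)C)(C(C)C)C(C)C)c1)[C@@H]1[C@H]2[C@H](CCC2=O)C1(C)C | intermediate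
27 | mixed anhydride of 26 with trifluoroacetic acid (not isolated) | O=C(OC(=O)C(F)(F)F)C(c1cc(CC=C(C)C)c(O[Si](C(C)C)(C(C)C)C(C)C)cc1Oc1cccc(O[Si](C(C)C)(C(C)C)C(C)C)c1)[C@@H]1[C@H]2[C@H](CCC2=O)C1(C)C | intermediate
28 | 11-[(1R,5S,7S)-6,6-dimethyl-2-oxobicyclo[3.2.0]heptan-7-yl]-2-(3-methylbut-2-en-1-yl)-3,7-bis(triisopropylsilyloxy)dibenz[b,f]oxepin-10(11H)-one, mixture at C11 | CC(C)=CCc1cc2c(cc1O[Si](C(C)C)(C(C)C)C(C)C)Oc1cc(O[Si](C(C)C)(C(C)C)C(C)C)ccc1C(=O)C2[C@@H]1[C@H]2[C@H](CCC2=O)C1(C)C | intermediate
29 | lithium C10 enolate of 28 (not isolated) | [Li+].CC(C)=CCc1cc2c(cc1O[Si](C(C)C)(C(C)C)C(C)C)Oc1cc(O[Si](C(C)C)(C(C)C)C(C)C)ccc1C([O-])=C2[C@@H]1[C@H]2[C@H](CCC2=O)C1(C)C | intermediate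
30 | 11-[(1R,2R,5S,7S)-2-hydroxy-2,6,6-trimethylbicyclo[3.2.0]heptan-7-yl]-2-(3-methylbut-2-en-1-yl)-3,7-bis(triisopropylsilyloxy)dibenz[b,f]oxepin-10(11H)-one, mixture at C11 | CC(C)=CCc1cc2c(cc1O[Si](C(C)C)(C(C)C)C(C)C)Oc1cc(O[Si](C(C)C)(C(C)C)C(C)C)ccc1C(=O)C2[C@@H]1[C@H]2[C@H](CC[C@@]2(C)O)C1(C)C | intermediate
31 | cyclic hemiketal of 30: tertiary oxygen bonded to C10, C10 bearing OH (not isolated) | CC(C)=CCc1cc2c(cc1O[Si](C(C)C)(C(C)C)C(C)C)Oc1cc(O[Si](C(C)C)(C(C)C)C(C)C)ccc1C1(O)C2[C@@H]2[C@H]3[C@H](CC[C@@]3(C)O1)C2(C)C | intermediate
32 | bis(triisopropylsilyl) ether of the target | CC(C)=CCc1cc2c(cc1O[Si](C(C)C)(C(C)C)C(C)C)Oc1cc(O[Si](C(C)C)(C(C)C)C(C)C)ccc1C1=C2[C@@H]2[C@H]3[C@H](CC[C@@]3(C)O1)C2(C)C | intermediate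
33 | CNP0185814.1: prenylated dihydroxydibenz[b,f]oxepine whose C10=C11 bond is shared with a pyran cis-fused to an all-cis 2,6,6-trimethylbicyclo[3.2.0]heptane, methyl exo | CC(C)=CCc1cc2c(cc1O)Oc1cc(O)ccc1C1=C2[C@@H]2[C@H]3[C@H](CC[C@@]3(C)O1)C2(C)C | target

## Step count and risks

Total: 18 steps. Longest linear sequence: 12 steps (14 through steps 7–18; equally 1 through steps 1–5 and 12–18).

**Step 13 (key step).** Most likely failure: inefficient cycloaddition, because the excited enol relaxes by rotation about its double bond or the enol share is lower than expected. The keto tautomer and the ketone product can then absorb and undergo Norrish cleavage on long irradiation, and the intermediate diradical can disproportionate instead of closing. Fallback, from 22: silylation with Me3SiCl/Et3N would lock the enol as the trimethylsilyl enol ether F1. Irradiation under the same filter would give the O-silylated tricyclic photoadduct F2. PPTS in methanol would remove the silyl group, and the freed cyclobutanol 24 opens to 25. This is the two-stage variant of the de Mayo reaction, and it removes the keto tautomer from the photolysis.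

**Step 2.** Most likely failure: low facial selectivity, because a terminal alkene with a flexible chain offers the chiral keteniminium ion little to discriminate. Fallback, from 4: the achiral keteniminium ion from N,N-dimethylisobutyramide (Tf2O, collidine) would give the racemic cyclobutanone F3. Its enantiomers would be separated by preparative chromatography on a chiral stationary phase, returning to 7. This replaces asymmetric induction by resolution at the first, cheapest stage.

**Step 15.** Most likely failure: acid-induced loss of the prenyl group (protonation by liberated trifluoroacetic acid, then addition or cyclisation onto the neighbouring silyloxy oxygen). The acyl trifluoroacetate may also be captured by the cyclopentanone enol as an enol lactone before ring B attacks. Fallback, from 18: the bromide would be carried in place of the prenyl group. Acylation of 18 with 20 (as in step 12) would give bromo keto ester F4, irradiation (as in step 13) bromo bicycloheptanone ester F5, and Me3SnOH the bromo acid F6. The Friedel–Crafts closure, now free to use stronger acid, would give bromo oxepinone F7. Stille coupling with Bu3SnCH2CH=CMe2 and Pd(PPh3)4 would then return to 28.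

**Step 16.** Most likely failure: deprotonation at the accessible cyclopentanone CH2 instead of the hindered C11–H. The cyclopentanone would then be masked and C10 exposed, so methyl would add to the wrong carbonyl or the cyclopentanone would return unchanged. Fallback, from 28: equilibrating soft enolisation (Me3SiCl, NaI, Et3N, MeCN) would give the isolable C10 trimethylsilyl enol ether F8. MeMgBr/CeCl3 would add to the only remaining ketone to give tertiary alcohol F9. PPTS would cleave the enol silane and close the pyran in the same operation, returning at 32.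

**Step 11.** Most likely failure: allylic transposition at palladium, giving the 1,1-dimethylallyl isomer, and slow oxidative addition next to the bulky silyloxy group. Fallback, from 18: Stille coupling with Bu3SnCH2CH=CH2 would give the allyl arene F10, where no regiochemical question exists. Cross-metathesis with 2-methylbut-2-ene (second-generation Grubbs catalyst, RuCl2(=CHPh)(PCy3)(H2IMes)) would convert allyl into prenyl and return to 19.

## Further compounds

F1 | step 13 | methyl 2-Ar-5-[(1S)-4,4-dimethylcyclobut-2-en-1-yl]-3-(trimethylsilyloxy)pent-2-enoate | COC(=O)C(c1cc(CC=C(C)C)c(O[Si](C(C)C)(C(C)C)C(C)C)cc1Oc1cccc(O[Si](C(C)C)(C(C)C)C(C)C)c1)=C(O[Si](C)(C)C)CC[C@H]1C=CC1(C)C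
F2 | step 13 | O-trimethylsilyl ether of photoadduct 24 | COC(=O)C1(c4cc(CC=C(C)C)c(O[Si](C(C)C)(C(C)C)C(C)C)cc4Oc4cccc(O[Si](C(C)C)(C(C)C)C(C)C)c4)[C@]2(O[Si](C)(C)C)CC[C@H]3[C@@H]2[C@@H]1C3(C)C
F3 | step 2 | racemic methyl 3-(2,2-dimethyl-3-oxocyclobutyl)propanoate | COC(=O)CCC1CC(=O)C1(C)C
F4 | step 15 | bromo analogue of 22 (Br in place of prenyl) | COC(=O)C(c1cc(Br)c(O[Si](C(C)C)(C(C)C)C(C)C)cc1Oc1cccc(O[Si](C(C)C)(C(C)C)C(C)C)c1)C(=O)CC[C@H]1C=CC1(C)C
F5 | step 15 | bromo analogue of 25 | COC(=O)C(c1cc(Br)c(O[Si](C(C)C)(C(C)C)C(C)C)cc1Oc1cccc(O[Si](C(C)C)(C(C)C)C(C)C)c1)[C@@H]1[C@H]2[C@H](CCC2=O)C1(C)C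
F6 | step 15 | bromo analogue of 26 | OC(=O)C(c1cc(Br)c(O[Si](C(C)C)(C(C)C)C(C)C)cc1Oc1cccc(O[Si](C(C)C)(C(C)C)C(C)C)c1)[C@@H]1[C@H]2[C@H](CCC2=O)C1(C)C
F7 | step 15 | bromo analogue of 28 (2-bromo oxepinone) | Brc1cc2c(cc1O[Si](C(C)C)(C(C)C)C(C)C)Oc1cc(O[Si](C(C)C)(C(C)C)C(C)C)ccc1C(=O)C2[C@@H]1[C@H]2[C@H](CCC2=O)C1(C)C
F8 | step 16 | C10 trimethylsilyl enol ether of 28 | CC(C)=CCc1cc2c(cc1O[Si](C(C)C)(C(C)C)C(C)C)Oc1cc(O[Si](C(C)C)(C(C)C)C(C)C)ccc1C(O[Si](C)(C)C)=C2[C@@H]1[C@H]2[C@H](CCC2=O)C1(C)C
F9 | step 16 | C10 trimethylsilyl enol ether of 30 | CC(C)=CCc1cc2c(cc1O[Si](C(C)C)(C(C)C)C(C)C)Oc1cc(O[Si](C(C)C)(C(C)C)C(C)C)ccc1C(O[Si](C)(C)C)=C2[C@@H]1[C@H]2[C@H](CC[C@@]2(C)O)C1(C)C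
F10 | step 11 | methyl 2-{5-allyl-4-(triisopropylsilyloxy)-2-[3-(triisopropylsilyloxy)phenoxy]phenyl}acetate | COC(=O)Cc1cc(CC=C)c(O[Si](C(C)C)(C(C)C)C(C)C)cc1Oc1cccc(O[Si](C(C)C)(C(C)C)C(C)C)c1
A1 | alternative 1 | diazo diquinanone monoketal (diazo carbon between ketone and ring fusion, CMe2 on the other side of the ketone) | [N-]=[N+]=C1[C@H]2[C@H](CCC23OCCO3)C(C)(C)C1=O
A2 | alternative 1 | methyl 6,6-dimethylbicyclo[3.2.0]heptane-7-carboxylate 2-dioxolane ketal | COC(=O)[C@@H]1[C@H]2[C@H](CCC23OCCO3)C1(C)C
A3 | alternative 2 | (R)-linalool | CC(C)=CCC[C@@](C)(O)C=C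
A4 | alternative 2 | (R)-5-methyl-5-(4-methylpent-3-en-1-yl)furan-2(5H)-one | CC(C)=CCC[C@@]1(C)OC(=O)C=C1
A5 | alternative 2 | tricyclic γ-lactone (cyclobutane fused to cyclopentane and lactone) | O=C1[C@@H]2[C@H]3[C@H](CC[C@@]3(C)O1)C2(C)C
A6 | alternative 3 | 1-[2-fluoro-4-(tert-butyldimethylsilyloxy)phenyl]-2-(2-hydroxy-2,6,6-trimethylbicyclo[3.2.0]heptan-7-yl)ethanone, configured as in A8 | O=C(C[C@@H]1[C@H]2[C@H](CC[C@@]2(C)O)C1(C)C)c1ccc(O[Si](C)(C)C(C)(C)C)cc1F
A7 | alternative 3 | 2-bromo-4-(3-methylbut-2-en-1-yl)-5-(tert-butyldimethylsilyloxy)phenol | Oc1cc(O[Si](C)(C)C(C)(C)C)c(CC=C(C)C)cc1Br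
A8 | alternative 3 | 11-(hydroxybicycloheptyl)dibenz[b,f]oxepin-10(11H)-one bis(tert-butyldimethylsilyl) ether, mixture at C11 | CC(C)=CCc1cc2c(cc1O[Si](C)(C)C(C)(C)C)Oc1cc(O[Si](C)(C)C(C)(C)C)ccc1C(=O)C2[C@@H]2[C@H]3[C@H](CC[C@@]3(C)O)C2(C)C
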